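Maackin is cut through benzene ring B. Numbering the dioxane O1, C2 (ring C), C3 (ring D), O4 and ring B C4a to C8a (styryl to ring A on C7), the neighbouring carbons C4a and C8a each hold a dioxane oxygen, so ring B can grow from two alkynyl ethers of the (2R,3R)-diol and the alkyne of a ring-A enyne. One ruthenium-catalysed [2+2+2] cycloaddition makes C4a–C8a, C5–C6 and C7–C8 and so closes the dioxane and ring B at once. Its precursor is the threo diol diether with HC≡C–O on C2 and Et3Si–C≡C–O on C3; the silyl group steers the styryl carbon to C7 and is lost in the final acid step.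

Key step: step 14

Remarks on the chemistry
- Assumption: the facial sense of the Davis oxidation is carried over from the parent deoxybenzoin enolate, for which the (−)-reagent gives (R)-benzoin. If needed, enantiomeric purity can be raised by recrystallisation of the hydroxy ketone or of the later dichlorovinyl alcohol.
- The target SMILES reads as (2R,3R), trans. Both C–O bonds at C2 and C3 are kept throughout, so a (1R,2R)-threo diol maps directly onto it.
- O1 is masked as a mixed ketal, not as a silyl ether. A silyl group next to a potassium alkoxide would wander between O1 and O4 and erase the distinction on which regiocontrol rests. Its removal with fluoride would also strip an alkynylsilane.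
- The mask on O1 is taken off at the acid-tolerant dichlorovinyl ether stage, because alkynyl ethers do not survive acid.
- The blocking group is Et3Si rather than Me3Si. Base-induced cleavage of C(sp)–SiEt3 is much slower, so it should survive K2CO3/MeOH and a neighbouring potassium alkoxide. Acid cleavage of the later aryl–Si bond is only slightly slower.
- All alkynyl ethers are kept at or below 25 °C, handled on base-washed glass and Et3N-deactivated silica, and used promptly.
- No base equilibration is planned at the end. The trans ring follows from the threo diol, and base would only expose the polyphenol to air oxidation.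

Step 1
Reactants: 1 3',4'-dihydroxyacetophenone
Product: 2 1-[3,4-bis(methoxymethoxy)phenyl]ethan-1-one
Conditions: MOMCl (3 equiv), i-Pr2NEt (4 equiv), CH2Cl2, 0 °C to rt
Reagents that add atoms: chloromethyl methyl ether (MOMCl), COCCl
Why: Amine-mediated O-alkylation of both phenols with the α-chloro ether (Williamson-type MOM protection) gives acetals that tolerate KH, n-BuLi and hydride and fall in the last acid step.

Step 2
Reactants: 3 5-bromobenzene-1,3-diol
Product: 4 1-bromo-3,5-bis(methoxymethoxy)benzene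
Conditions: MOMCl (3 equiv), i-Pr2NEt (4 equiv), CH2Cl2, 0 °C to rt
Reagents that add atoms: chloromethyl methyl ether (MOMCl), COCCl
Why: The same Williamson-type MOM protection masks the resorcinol of ring C and leaves the aryl bromide ready for cross-coupling.

Step 3
Reactants: 2 1-[3,4-bis(methoxymethoxy)phenyl]ethan-1-one; 4 1-bromo-3,5-bis(methoxymethoxy)benzene
Product: 5 1-[3,4-bis(methoxymethoxy)phenyl]-2-[3,5-bis(methoxymethoxy)phenyl]ethan-1-one
Conditions: Pd2(dba)3 (1.5 mol %), Xantphos (3.5 mol %), NaOt-Bu (1.3 equiv), toluene, 80 °C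
Reagents that add atoms: none
Why: Palladium-catalysed α-arylation of a ketone enolate (Buchwald–Hartwig type: oxidative addition of 4 to zerovalent palladium, enolate binding, reductive elimination) joins C2 to ring C, the wide-bite-angle ligand favouring monoarylation, and puts the carbonyl (future C3–O4) next to ring D so that the two oxygens are distinguishable from here on.

Step 4
Reactants: 5 1-[3,4-bis(methoxymethoxy)phenyl]-2-[3,5-bis(methoxymethoxy)phenyl]ethan-1-one
Product: 7 (2R)-1-[3,4-bis(methoxymethoxy)phenyl]-2-[3,5-bis(methoxymethoxy)phenyl]-2-hydroxyethan-1-one, via sodium enolate 6 (not isolated)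
Conditions: NaN(SiMe3)2 (1.2 equiv), THF, −78 °C; (1R)-(−)-(10-camphorsulfonyl)oxaziridine (1.4 equiv), −78 °C; sat. aq NH4Cl, −78 °C
Reagents that add atoms: (1R)-(−)-(10-camphorsulfonyl)oxaziridine, CC1(C)[C@H]2CC[C@@]13CS(=O)(=O)N4O[C@]34C2
Why: Davis oxidation: the (Z)-enolate attacks the electrophilic oxaziridine oxygen and the camphor scaffold shields one enolate face, which sets C2 as R under reagent control by analogy with the parent deoxybenzoin enolate.

Step 5
Reactants: 7 (2R)-1-[3,4-bis(methoxymethoxy)phenyl]-2-[3,5-bis(methoxymethoxy)phenyl]-2-hydroxyethan-1-one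
Product: 8 (2R)-1-[3,4-bis(methoxymethoxy)phenyl]-2-[3,5-bis(methoxymethoxy)phenyl]-2-[(2-methoxypropan-2-yl)oxy]ethan-1-one
Conditions: 2-methoxypropene (5 equiv), PPTS (5 mol %), CH2Cl2, 0 °C; Et3N quench
Reagents that add atoms: 2-methoxypropene, C=C(C)OC
Why: Acid-catalysed addition of the hydroxyl group to the enol ether (mixed-ketal protection) runs without base so C2 is not epimerised, adds no stereocentre, and gives a group that unlike a silyl or acyl group cannot migrate to a neighbouring alkoxide.

Step 6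
Reactants: 8 (2R)-1-[3,4-bis(methoxymethoxy)phenyl]-2-[3,5-bis(methoxymethoxy)phenyl]-2-[(2-methoxypropan-2-yl)oxy]ethan-1-one
Product: 9 (1R,2R)-1-[3,4-bis(methoxymethoxy)phenyl]-2-[3,5-bis(methoxymethoxy)phenyl]-2-[(2-methoxypropan-2-yl)oxy]ethan-1-ol
Conditions: KBH(s-Bu)3 (1.5 equiv), THF, −78 °C; then NaOH, H2O2, 0 °C
Reagents that add atoms: none
Why: Substrate-controlled hydride reduction under non-chelating conditions: in the polar Felkin–Anh arrangement the C2–O bond stands perpendicular to the carbonyl and the bulky borohydride passes the C2 hydrogen, which sets C3 as R and gives the threo (1R,2R) alcohol with O4–H free.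

Step 7
Reactants: 9 (1R,2R)-1-[3,4-bis(methoxymethoxy)phenyl]-2-[3,5-bis(methoxymethoxy)phenyl]-2-[(2-methoxypropan-2-yl)oxy]ethan-1-ol; 10 trichloroethylene
Product: 12 O4-[(E)-1,2-dichloroethenyl] ether of 9, via potassium alkoxide 11 (not isolated)
Conditions: KH (2.2 equiv), THF, 0 °C to rt; Cl2C=CHCl (1.2 equiv), −50 °C to rt
Reagents that add atoms: none
Why: First half of the dichlorovinyl ether route to alkynyl ethers: base strips HCl from 10 to give dichloroacetylene, to which alkoxide 11 adds in anti fashion to give the (E)-1,2-dichlorovinyl ether, no bond at C2 or C3 being broken.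

Step 8
Reactants: 12 O4-[(E)-1,2-dichloroethenyl] ether of 9
Product: 13 (1R,2R)-2-[3,4-bis(methoxymethoxy)phenyl]-2-{[(E)-1,2-dichloroethenyl]oxy}-1-[3,5-bis(methoxymethoxy)phenyl]ethan-1-ol
Conditions: PPTS (10 mol %), MeOH, 0 °C
Reagents that add atoms: none
Why: Acid-catalysed transketalisation to methanol removes the tertiary mixed ketal far faster than the aryl MOM acetals react, and the electron-poor dichlorovinyl ether is inert to such weak acid.

Step 9
Reactants: 13 (1R,2R)-2-[3,4-bis(methoxymethoxy)phenyl]-2-{[(E)-1,2-dichloroethenyl]oxy}-1-[3,5-bis(methoxymethoxy)phenyl]ethan-1-ol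
Product: 18 (1R,2R)-2-[3,4-bis(methoxymethoxy)phenyl]-1-[3,5-bis(methoxymethoxy)phenyl]-2-{[(triethylsilyl)ethynyl]oxy}ethan-1-ol, via lithium alkoxide 14 (not isolated), via trimethylsilyl ether 15 (not isolated), via lithium acetylide 16 (not isolated), via bis-silyl diether 17 (not isolated)
Conditions: n-BuLi (1.0 equiv), THF, −78 °C; Me3SiCl (1.0 equiv), −78 to 0 °C; n-BuLi (2.3 equiv), −78 to −40 °C; Et3SiCl (1.3 equiv), −78 to 0 °C; then MeOH, K2CO3 (0.3 equiv), 0 °C
Reagents that add atoms: chlorotriethylsilane, CC[Si](CC)(CC)Cl; chlorotrimethylsilane, C[Si](C)(C)Cl (its atoms stay in 15, 16 and 17 only)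
Why: Second half of the dichlorovinyl ether route: with O1 parked as its Me3Si ether, n-BuLi eliminates HCl and exchanges the remaining chlorine for lithium, acetylide 16 is capped by Et3SiCl, and base-catalysed methanolysis then frees O1–H because an O–SiMe3 bond is cleaved much faster than the hindered C(sp)–SiEt3 bond.

Step 10
Reactants: 18 (1R,2R)-2-[3,4-bis(methoxymethoxy)phenyl]-1-[3,5-bis(methoxymethoxy)phenyl]-2-{[(triethylsilyl)ethynyl]oxy}ethan-1-ol; 10 trichloroethylene
Product: 22 (1R,2R)-1-[3,4-bis(methoxymethoxy)phenyl]-2-[3,5-bis(methoxymethoxy)phenyl]ethane-1,2-diol 2-ethynyl 1-[(triethylsilyl)ethynyl] diether, via potassium alkoxide 19 (not isolated), via dichlorovinyl ether 20 (not isolated), via lithium acetylide 21 (not isolated)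
Conditions: KH (2.5 equiv), THF, 0 °C; Cl2C=CHCl (1.2 equiv), −50 to 20 °C; n-BuLi (3 equiv), −78 to −40 °C; H2O, −78 to 0 °C
Reagents that add atoms: none
Why: The same two-stage dichlorovinyl ether route run in one flask on O1, with a proton instead of a silyl chloride as the final electrophile; n-BuLi at −78 °C leaves the Et3Si-capped alkyne alone and both C–O bonds at the stereocentres stay intact.

Step 11
Reactants: 23 3,5-dihydroxybenzaldehyde
Product: 24 3,5-bis(methoxymethoxy)benzaldehyde
Conditions: MOMCl (3 equiv), i-Pr2NEt (4 equiv), CH2Cl2, 0 °C to rt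
Reagents that add atoms: chloromethyl methyl ether (MOMCl), COCCl
Why: Williamson-type MOM protection of the ring-A resorcinol, matched to the protecting groups of the other rings so that one acid step clears all of them.

Step 12
Reactants: 25 3-bromo-1-(trimethylsilyl)prop-1-yne
Product: 26 diethyl [3-(trimethylsilyl)prop-2-yn-1-yl]phosphonate
Conditions: P(OEt)3 (neat, 1.5 equiv), 120 °C
Reagents that add atoms: triethyl phosphite, CCOP(OCC)OCC
Why: Michaelis–Arbuzov reaction: SN2 attack of phosphorus on the propargylic bromide followed by dealkylation of the phosphonium salt by bromide, the silyl cap disfavouring allene formation.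

Step 13
Reactants: 26 diethyl [3-(trimethylsilyl)prop-2-yn-1-yl]phosphonate; 24 3,5-bis(methoxymethoxy)benzaldehyde
Product: 29 (E)-1-(but-1-en-3-yn-1-yl)-3,5-bis(methoxymethoxy)benzene, via lithiated phosphonate 27 (not isolated), via silyl-capped enyne 28 (not isolated)
Conditions: LiN(SiMe3)2 (1.1 equiv), THF, −78 °C; 24, −78 to 0 °C; then MeOH, K2CO3 (0.5 equiv), rt
Reagents that add atoms: none
Why: Horner–Wadsworth–Emmons olefination of the aromatic aldehyde with the stabilised propargylic phosphonate anion should give the (E)-enyne, and K2CO3/MeOH then cleaves the labile C(sp)–SiMe3 bond to free the terminal alkyne.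

Step 14
Reactants: 22 (1R,2R)-1-[3,4-bis(methoxymethoxy)phenyl]-2-[3,5-bis(methoxymethoxy)phenyl]ethane-1,2-diol 2-ethynyl 1-[(triethylsilyl)ethynyl] diether; 29 (E)-1-(but-1-en-3-yn-1-yl)-3,5-bis(methoxymethoxy)benzene
Product: 30 (2R,3R)-3-[3,4-bis(methoxymethoxy)phenyl]-2-[3,5-bis(methoxymethoxy)phenyl]-7-{(E)-2-[3,5-bis(methoxymethoxy)phenyl]ethenyl}-5-(triethylsilyl)-2,3-dihydro-1,4-benzodioxine
Conditions: Cp*RuCl(cod) (10 mol %), 29 (2.5 equiv), ClCH2CH2Cl (passed through basic Al2O3), 20 °C, 22 added over 4 h, Ar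
Reagents that add atoms: none
Why: Proposed new method: Cp*RuCl, freed from cod, should bind both electron-rich alkynyl ethers of 22 and couple them oxidatively to a ruthenacyclopentadiene that already contains the C4a–C8a bond, after which the alkyne of 29 inserts and reductive elimination releases benzene ring B. The closest known reaction type is the Cp*RuCl(cod)- or rhodium-catalysed [2+2+2] cycloaddition of tethered 1,6- and 1,7-diynes with terminal alkynes at room temperature; what has not been shown is a diyne whose tether is joined through two alkynyl ether oxygens. The 1,4-dioxane ring closes in the oxidative coupling as a six-membered ring fused to the metallacycle (the O1–C2–C3–O4 tether makes 22 a 1,7-diyne whose gauche conformer brings the alkynes together), and ring B closes by formation of C5–C6 and C7–C8 in the insertion and reductive elimination. No stereocentre is formed and no bond to C2 or C3 is touched, so the (2R,3R) configuration passes through unchanged. Regioselectivity is needed and is secured by the Et3Si group on C5, which blocks its side of the metallacycle so that the unsubstituted enyne carbon becomes C6 next to silicon and the styryl-bearing carbon becomes C7, the meta outcome known for diynes with one substituted terminus. Chemoselectivity for the cross reaction over self-coupling is sought by slow addition of 22 to excess 29, the conjugated alkene of 29 being a far poorer partner than its terminal alkyne, and 20 °C keeps the benzylic alkynyl ethers below the onset of their [3,3] shift and retro-ene decay.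

Step 15
Reactants: 30 (2R,3R)-3-[3,4-bis(methoxymethoxy)phenyl]-2-[3,5-bis(methoxymethoxy)phenyl]-7-{(E)-2-[3,5-bis(methoxymethoxy)phenyl]ethenyl}-5-(triethylsilyl)-2,3-dihydro-1,4-benzodioxine
Product: 31 maackin, (2R,3R)-3-(3,4-dihydroxyphenyl)-2-(3,5-dihydroxyphenyl)-7-[(E)-2-(3,5-dihydroxyphenyl)ethenyl]-2,3-dihydro-1,4-benzodioxine
Conditions: HCl (3 M in MeOH), THF, degassed, 50 °C, Ar
Reagents that add atoms: none
Why: Brønsted acid in methanol transacetalises all six MOM ethers to dimethoxymethane and protonates C5 ipso to silicon (protodesilylation through a β-silicon-stabilised arenium ion, activated by the ortho O4), while C2–O1 has no para donor to ionise and any reversible opening at C3–O4 can only return to the more stable trans ring, so the (2R,3R) configuration should hold.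

Compound list
1 | 3',4'-dihydroxyacetophenone | CC(=O)c1ccc(O)c(O)c1 | starting material
2 | 1-[3,4-bis(methoxymethoxy)phenyl]ethan-1-one | CC(=O)c1ccc(OCOC)c(OCOC)c1 | intermediate
3 | 5-bromobenzene-1,3-diol | Oc1cc(O)cc(Br)c1 | starting material
4 | 1-bromo-3,5-bis(methoxymethoxy)benzene | COCOc1cc(Br)cc(OCOC)c1 | intermediate
5 | 1-[3,4-bis(methoxymethoxy)phenyl]-2-[3,5-bis(methoxymethoxy)phenyl]ethan-1-one | O=C(Cc1cc(OCOC)cc(OCOC)c1)c1ccc(OCOC)c(OCOC)c1 | intermediate
6 | sodium (Z)-enolate of 5 | [Na+].[O-]/C(=C\c1cc(OCOC)cc(OCOC)c1)c1ccc(OCOC)c(OCOC)c1 | intermediate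
7 | (2R)-1-[3,4-bis(methoxymethoxy)phenyl]-2-[3,5-bis(methoxymethoxy)phenyl]-2-hydroxyethan-1-one | O[C@H](c1cc(OCOC)cc(OCOC)c1)C(=O)c1ccc(OCOC)c(OCOC)c1 | intermediate
8 | (2R)-1-[3,4-bis(methoxymethoxy)phenyl]-2-[3,5-bis(methoxymethoxy)phenyl]-2-[(2-methoxypropan-2-yl)oxy]ethan-1-one | COC(C)(C)O[C@H](c1cc(OCOC)cc(OCOC)c1)C(=O)c1ccc(OCOC)c(OCOC)c1 | intermediate
9 | (1R,2R)-1-[3,4-bis(methoxymethoxy)phenyl]-2-[3,5-bis(methoxymethoxy)phenyl]-2-[(2-methoxypropan-2-yl)oxy]ethan-1-ol | COC(C)(C)O[C@H](c1cc(OCOC)cc(OCOC)c1)[C@@H](c1ccc(OCOC)c(OCOC)c1)O | intermediate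
10 | trichloroethylene | ClC=C(Cl)Cl | starting material
11 | potassium alkoxide of 9 | COC(C)(C)O[C@H](c1cc(OCOC)cc(OCOC)c1)[C@@H](c1ccc(OCOC)c(OCOC)c1)[O-].[K+] | intermediate
12 | O4-[(E)-1,2-dichloroethenyl] ether of 9, (1R,2R) | COC(C)(C)O[C@H](c1cc(OCOC)cc(OCOC)c1)[C@@H](c1ccc(OCOC)c(OCOC)c1)O/C(Cl)=C\Cl | intermediate
13 | (1R,2R)-2-[3,4-bis(methoxymethoxy)phenyl]-2-{[(E)-1,2-dichloroethenyl]oxy}-1-[3,5-bis(methoxymethoxy)phenyl]ethan-1-ol | O[C@H](c1cc(OCOC)cc(OCOC)c1)[C@@H](c1ccc(OCOC)c(OCOC)c1)O/C(Cl)=C\Cl | intermediate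
14 | lithium alkoxide of 13 | [Li+].[O-][C@H](c1cc(OCOC)cc(OCOC)c1)[C@@H](c1ccc(OCOC)c(OCOC)c1)O/C(Cl)=C\Cl | intermediate
15 | O1-trimethylsilyl ether of 13 | C[Si](C)(C)O[C@H](c1cc(OCOC)cc(OCOC)c1)[C@@H](c1ccc(OCOC)c(OCOC)c1)O/C(Cl)=C\Cl | intermediate
16 | lithium acetylide on O4 (O1 as Me3Si ether) | C[Si](C)(C)O[C@H](c1cc(OCOC)cc(OCOC)c1)[C@@H](c1ccc(OCOC)c(OCOC)c1)OC#C[Li] | intermediate
17 | O1-trimethylsilyl O4-[(triethylsilyl)ethynyl] diether | C[Si](C)(C)O[C@H](c1cc(OCOC)cc(OCOC)c1)[C@@H](c1ccc(OCOC)c(OCOC)c1)OC#C[Si](CC)(CC)CC | intermediate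
18 | (1R,2R)-2-[3,4-bis(methoxymethoxy)phenyl]-1-[3,5-bis(methoxymethoxy)phenyl]-2-{[(triethylsilyl)ethynyl]oxy}ethan-1-ol | O[C@H](c1cc(OCOC)cc(OCOC)c1)[C@@H](c1ccc(OCOC)c(OCOC)c1)OC#C[Si](CC)(CC)CC | intermediate
19 | potassium alkoxide of 18 | [K+].[O-][C@H](c1cc(OCOC)cc(OCOC)c1)[C@@H](c1ccc(OCOC)c(OCOC)c1)OC#C[Si](CC)(CC)CC | intermediate
20 | O1-[(E)-1,2-dichloroethenyl] ether of 18 | Cl\C=C(Cl)/O[C@H](c1cc(OCOC)cc(OCOC)c1)[C@@H](c1ccc(OCOC)c(OCOC)c1)OC#C[Si](CC)(CC)CC | intermediate
21 | lithium acetylide of 22 (on the O1 alkyne) | [Li]C#CO[C@H](c1cc(OCOC)cc(OCOC)c1)[C@@H](c1ccc(OCOC)c(OCOC)c1)OC#C[Si](CC)(CC)CC | intermediate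
22 | (1R,2R)-1-[3,4-bis(methoxymethoxy)phenyl]-2-[3,5-bis(methoxymethoxy)phenyl]ethane-1,2-diol 2-ethynyl 1-[(triethylsilyl)ethynyl] diether | C#CO[C@H](c1cc(OCOC)cc(OCOC)c1)[C@@H](c1ccc(OCOC)c(OCOC)c1)OC#C[Si](CC)(CC)CC | intermediate
23 | 3,5-dihydroxybenzaldehyde | O=Cc1cc(O)cc(O)c1 | starting material
24 | 3,5-bis(methoxymethoxy)benzaldehyde | O=Cc1cc(OCOC)cc(OCOC)c1 | intermediate
25 | 3-bromo-1-(trimethylsilyl)prop-1-yne | C[Si](C)(C)C#CCBr | starting material
26 | diethyl [3-(trimethylsilyl)prop-2-yn-1-yl]phosphonate | CCOP(=O)(CC#C[Si](C)(C)C)OCC | intermediate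
27 | lithiated phosphonate from 26 | [Li+].CCOP(=O)([CH-]C#C[Si](C)(C)C)OCC | intermediate
28 | (E)-[4-[3,5-bis(methoxymethoxy)phenyl]but-3-en-1-yn-1-yl]trimethylsilane | C[Si](C)(C)C#C/C=C/c1cc(OCOC)cc(OCOC)c1 | intermediate
29 | (E)-1-(but-1-en-3-yn-1-yl)-3,5-bis(methoxymethoxy)benzene | C#C/C=C/c1cc(OCOC)cc(OCOC)c1 | intermediate
30 | (2R,3R)-5-triethylsilyl hexakis(methoxymethyl) ether of maackin | COCOc1cc(OCOC)cc(/C=C/c2cc([Si](CC)(CC)CC)c3c(c2)O[C@H](c2cc(OCOC)cc(OCOC)c2)[C@@H](c2ccc(OCOC)c(OCOC)c2)O3)c1 | intermediate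
31 | maackin, (2R,3R) | Oc1cc(O)cc(/C=C/c2ccc3c(c2)O[C@H](c2cc(O)cc(O)c2)[C@@H](c2ccc(O)c(O)c2)O3)c1 | target

Total step count: 15. Longest linear sequence: 11 (steps 1, 3, 4, 5, 6, 7, 8, 9, 10, 14, 15).

Steps most likely to fail

Step 14.
- What may go wrong: decay of the benzylic alkynyl ethers on the metal or on standing ([3,3] shift, ketene formation); self-coupling of the diyne or of the enyne; sluggish oxidative coupling of a 1,7-diyne that carries a silyl terminus; erosion of regiocontrol.
- Fallback (known chemistry, ring B bought instead of built): it sets out from 9 and comes back at 31. Alkoxide 11, made from 9 with KH, displaces fluoride from commercial 3-bromo-4-fluorobenzaldehyde (SNAr activated by the para formyl group, THF/DMF, 0 °C to rt) to give the O4 aryl ether F1. Aqueous acetic acid in THF removes the ketal to give the bromo alcohol F2. Palladium-catalysed intramolecular aryl etherification (Pd(OAc)2, a bulky di-tert-butyl biaryl phosphine, Cs2CO3, toluene, 80 °C) joins O1 to C8a and gives the benzodioxine aldehyde F3. Wittig methylenation (Ph3PCH3Br, KOt-Bu, THF) gives the styrene F4. Heck coupling with bromide 4 (Pd(OAc)2, P(o-tol)3, Et3N, DMF, 100 °C) gives the hexakis(methoxymethyl) ether of maackin F5. The conditions of step 15 then deliver 31.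

Step 10.
- What may go wrong: the potassium alkoxide may attack its neighbour before dichloroacetylene traps it. The possible paths are silyl transfer from carbon to oxygen, 5-exo addition to the triple bond, or displacement of the ynolate at C3 with epoxide formation.
- Fallback (no free alkoxide): it sets out from 18 and comes back at 22. Acylation (Ac2O, Et3N, DMAP, CH2Cl2, 0 °C) gives the acetate F6. Enolisation and O-phosphorylation (LiN(i-Pr)2, then ClP(O)(OEt)2, THF, −78 °C) give the ketene acetal phosphate F7. β-Elimination with t-BuLi (−78 °C) followed by a water quench, the known enol phosphate route from acetates to 1-ethynyl ethers, gives 22.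

Step 6.
- What may go wrong: poor facial selectivity if the ketal oxygens bind the cation or if ring C rather than the C2–O bond takes the perpendicular position, and partial enolisation with loss of configuration at C2.
- Fallback (catalyst control in place of substrate control): it sets out from 8 and comes back at 9. Asymmetric transfer hydrogenation with RuCl[(S,S)-TsDPEN](p-cymene) and HCO2Na in water/i-PrOH at 40 °C is used. This medium is near neutral, so the ketal is spared. The catalyst's known aryl-ketone face preference corresponds to R at C3, matched with (R)-C2 as in the reduction of benzoin. This fallback makes no compound outside the list (F0).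

Further compounds
F1 | step 14 | 3-bromo-4-{(1R,2R)-1-[3,4-bis(methoxymethoxy)phenyl]-2-[3,5-bis(methoxymethoxy)phenyl]-2-[(2-methoxypropan-2-yl)oxy]ethoxy}benzaldehyde | COC(C)(C)O[C@H](c1cc(OCOC)cc(OCOC)c1)[C@@H](c1ccc(OCOC)c(OCOC)c1)Oc1ccc(C=O)cc1Br
F2 | step 14 | 3-bromo-4-{(1R,2R)-1-[3,4-bis(methoxymethoxy)phenyl]-2-[3,5-bis(methoxymethoxy)phenyl]-2-hydroxyethoxy}benzaldehyde | O[C@H](c1cc(OCOC)cc(OCOC)c1)[C@@H](c1ccc(OCOC)c(OCOC)c1)Oc1ccc(C=O)cc1Br
F3 | step 14 | (2R,3R)-3-[3,4-bis(methoxymethoxy)phenyl]-2-[3,5-bis(methoxymethoxy)phenyl]-2,3-dihydro-1,4-benzodioxine-7-carbaldehyde | O=Cc1ccc2c(c1)O[C@H](c1cc(OCOC)cc(OCOC)c1)[C@@H](c1ccc(OCOC)c(OCOC)c1)O2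
F4 | step 14 | (2R,3R)-3-[3,4-bis(methoxymethoxy)phenyl]-2-[3,5-bis(methoxymethoxy)phenyl]-7-ethenyl-2,3-dihydro-1,4-benzodioxine | C=Cc1ccc2c(c1)O[C@H](c1cc(OCOC)cc(OCOC)c1)[C@@H](c1ccc(OCOC)c(OCOC)c1)O2
F5 | step 14 | (2R,3R)-hexakis(methoxymethyl) ether of maackin | COCOc1cc(OCOC)cc(/C=C/c2ccc3c(c2)O[C@H](c2cc(OCOC)cc(OCOC)c2)[C@@H](c2ccc(OCOC)c(OCOC)c2)O3)c1
F6 | step 10 | (1R,2R)-2-[3,4-bis(methoxymethoxy)phenyl]-1-[3,5-bis(methoxymethoxy)phenyl]-2-{[(triethylsilyl)ethynyl]oxy}ethyl acetate | CC(=O)O[C@H](c1cc(OCOC)cc(OCOC)c1)[C@@H](c1ccc(OCOC)c(OCOC)c1)OC#C[Si](CC)(CC)CC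
F7 | step 10 | diethyl 1-{(1R,2R)-2-[3,4-bis(methoxymethoxy)phenyl]-1-[3,5-bis(methoxymethoxy)phenyl]-2-{[(triethylsilyl)ethynyl]oxy}ethoxy}ethenyl phosphate | C=C(OP(=O)(OCC)OCC)O[C@H](c1cc(OCOC)cc(OCOC)c1)[C@@H](c1ccc(OCOC)c(OCOC)c1)OC#C[Si](CC)(CC)CC
F0 | step 6 | none | none
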